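All runs are calculated on assumed constants; scatter was added.

**Two routes.** Over 40 h the starting material leaves by two routes: through the catalyst to target, and without the catalyst to uncatalysed product.

| flask | starting material | second substrate | free catalyst | remark | time |
|---|---|---|---|---|---|
| green | 0.14 M | 0.28 M | 70 µM | run made earlier |  |
| teal | 0.14 M | 0.14 M | 70 µM | run made earlier |  |
| amber | 0.14 M | 0.56 M | 70 µM | run made earlier |  |
| ochre | 0.14 M | 0.28 M | 100 µM | run made earlier |  |
| Thursday's | 0.14 M (fed, over 4.0 h) | 0.280 M | 70 µM | all else is in the flask from the start; the feed brings no volume worth counting | 40 h |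
| Saturday's | 0.14 M | 0.280 M | 70 µM | everything together at the start | 40 h |
| Tuesday's | 0.14 M | 0.280 M (fed, over 15 h) | 70 µM | all else is in the flask from the start; the feed brings no volume worth counting | 40 h |
| Friday's | 0.14 M (fed, over 15 h) | 0.280 M | 70 µM | all else is in the flask from the start; the feed brings no volume worth counting | 40 h |

| run | time / h | target / % | uncatalysed product / % |
|---|---|---|---|
| green | 3.00 | 6 | 5 |
| green | 8.00 | 10 | 17 |
| green | 15.0 | 18 | 30 |
| green | 40.0 | 35 | 48 |
| teal | 8.00 | 16 | 17 |
| teal | 15.0 | 27 | 26 |
| teal | 25.0 | 33 | 36 |
| teal | 30.0 | 38 | 39 |
| amber | 8.00 | 8 | 16 |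
| amber | 15.0 | 11 | 29 |
| amber | 25.0 | 15 | 43 |
| amber | 30.0 | 16 | 48 |
| ochre | 4.00 | 6 | 8 |
| ochre | 12.0 | 21 | 21 |
| ochre | 20.0 | 31 | 34 |
| ochre | 30.0 | 37 | 40 |

(scatter of a reading: 1.5 percentage points)

- for target the idle complex is counted in
- reactions considered so far: catalyst intermediate B -> free catalyst + second product; starting material -> uncatalysed product; catalyst intermediate A -> free catalyst + target; starting material + free catalyst <-> catalyst intermediate A; second substrate + free catalyst <-> catalyst intermediate B; free catalyst + target <-> idle complex

- the best flask by share of target in target plus uncatalysed product; "all alike" if 1.5 percentage points covers them all (Thursday's / Saturday's / Tuesday's / Friday's / all alike)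
- share of target in target plus uncatalysed product at the end, Thursday's
- share of target in target plus uncatalysed product at the end, Saturday's
- share of target in target plus uncatalysed product at the end, Tuesday's
- share of target in target plus uncatalysed product at the end, Friday's

**Waste ratio.** Divide the rate of one route by the other and time drops out. What remains is the waste ratio: uncatalysed product made per target made, the inverse of a selectivity factor. The teal run, with half a charge of second substrate, reads 1.03. The amber run, with twice a charge, reads 3.00. So a straight line through these two readings climbs by 1.32 per charge of second substrate, the waste slope, and reaches 0.368 at zero second substrate, an extrapolation that no run shows. The teal run reads 1.06 at 8.00 h and 1.03 at 30.0 h, so I expect feeding starting material to leave Thursday's and Friday's near Saturday's.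

**Two extremes.** With the full charge of second substrate held throughout, the extreme nearer Saturday's, the line gives a ratio of 1.68 and a target share of 37.3%. At the other extreme, the line's value at zero second substrate, read as a share, is 73.1%; this is an extrapolation, not a reading. I place Tuesday's between them, since its second substrate is fed in steadily over 15 h. The green run shows 30% uncatalysed product at 15.0 h and 48% at 40.0 h. If the second substrate climbs to the full charge during the feed, the line puts target per uncatalysed product at an average of 1.16 during the feed and 0.595 afterwards. So I reckon 45.3% target and a share of 48.6%.

**The forecast.** It gives 43% for Thursday's, 42% for Saturday's, 51% for Tuesday's and 45% for Friday's, and names Tuesday's as best. It holds that “Feeding starting material should gain little”. My Tuesday's share is lower than its figure, and my full-charge share is lower than its Saturday's figure.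

**The result.** The flasks give 40.3% for Thursday's, 39.9% for Saturday's, 46.7% for Tuesday's and 41.4% for Friday's, so the best is Tuesday's.

    catalyst intermediate B → free catalyst + second product (k = 1.10 min⁻¹)
    starting material → uncatalysed product (k = 4.30 × 10⁻⁴ min⁻¹)
    catalyst intermediate A → free catalyst + target (k = 3.10 min⁻¹)
    starting material + free catalyst ⇌ catalyst intermediate A (K = 6.50 L mol⁻¹, k = 420 L mol⁻¹ min⁻¹)
    second substrate + free catalyst ⇌ catalyst intermediate B (K = 43.0 L mol⁻¹, k = 19.0 L mol⁻¹ min⁻¹)
    free catalyst + target ⇌ idle complex, settled at all times (K = 14.0 L mol⁻¹)

**Neighbouring flask.** Take Saturday's with 0.11 M of second substrate, which is 0.393 of its charge. The waste slope 1.32 and the line's zero value 0.368 give a ratio of 0.885, and so a target share of 53.1%. That flask gives 51.2%, with 43.1% uncatalysed product and 11.6% starting material left at 40.0 h.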